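I started from what stays constant in these racemate runs: free catalyst and partner stand as the same factors in the steps of both substrates.

| flask | left-handed substrate | right-handed substrate | partner | free catalyst | impurity | remark | time |
|---|---|---|---|---|---|---|---|
| Friday's | 0.082 M | 0.082 M | 0.164 M | 4.8 mM | 0.80 mM | run made earlier |  |
| Sunday's | 0.082 M | 0.082 M | 0.164 M | 4.8 mM | 1.8 mM | run made earlier |  |
| flask | 0.082 M | 0.082 M | 0.164 M | 4.8 mM | 1.2 mM |  | 30 min |

- Friday's (time / min: left-handed substrate / %, right-handed substrate / %): 3.00: 38.9, 44.0; 6.00: 34.8, 40.0; 10.0: 31.7, 39.8; 15.0: 27.2, 37.2; 20.0: 28.9, 36.2; 25.0: 23.9, 36.1
- Sunday's (time / min: left-handed substrate / %, right-handed substrate / %): 1.33: 44.3, 46.3; 4.00: 40.3, 44.6; 6.00: 35.3, 41.9; 10.0: 31.5, 38.4; 15.0: 30.6, 38.7; 20.0: 27.6, 38.5; 25.0: 29.2, 37.0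

(standard deviation of a reading: 1 percentage point)

- free catalyst is single-handed; left-handed substrate and right-handed substrate are mirror images of each other, charged as a racemate, each of them at the stated concentration
- steps thought possible: 2 free catalyst -> spent catalyst B; free catalyst + impurity -> spent catalyst A; partner + free catalyst + left-handed substrate -> free catalyst + left-handed product; left-handed product <-> right-handed product; partner + free catalyst + right-handed substrate -> free catalyst + right-handed product
- an excess is the difference of the two amounts in percent of their sum
- an excess is below zero if the other one leads

* part of the left-handed substrate and right-handed substrate charged together that has reacted at 30 min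
* excess of left-handed product over right-handed product in the product at 30 min
* excess of right-handed substrate over left-handed substrate among what is left of the two at 30 min

Two things in the runs seemed not to fit. By its readings, Friday's run lost substrate 13.0 times more slowly from 15.0 min to 25.0 min than in its first 3.00 min, yet the contest between the substrates did not seem to shift with it.

Dividing the rate laws of the two substrate steps clears this up: free catalyst and partner cancel. However far the speed falls, the logarithm of the part of its charge left of the left-handed substrate, over the same logarithm for the right-handed substrate, should stay constant. I solved this at both ends. Friday's reading at 3.00 min and Sunday's at 4.00 min gave 1.93, and the last two readings of both runs gave 2.00, about the same. I carried the late reading as the selectivity factor.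

The forecast gave 38% reacted, a product excess of 22% and a substrate excess of 15%, noting of the runs that “they cannot show product interconversion”. On its conversion, with the factor taken as 2, I reckoned 72.1% of the right-handed substrate's charge left, hence a substrate excess of 16.2%, differing from its figure.

The flask gave 38.6% reacted, a substrate excess of 16.6% and a product excess of 0.117%. By their interconversion step alone, left-handed and right-handed product relax into each other with a half-life of 0.619 min, both ways together, short against the 30 min of the flask.

    2 free catalyst → spent catalyst B (k = 60.0 L mol⁻¹ min⁻¹)
    free catalyst + impurity → spent catalyst A (k = 17000 L mol⁻¹ min⁻¹)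
    partner + free catalyst + left-handed substrate → free catalyst + left-handed product (k = 240 L² mol⁻² min⁻¹)
    left-handed product ⇌ right-handed product (k = 0.560 min⁻¹)
    partner + free catalyst + right-handed substrate → free catalyst + right-handed product (k = 120 L² mol⁻² min⁻¹)

In this flask 51% of the left-handed substrate's charge remained, and the factor turns that into 71.5% of the right-handed substrate's charge, where 72% stood. In the neighbour flask with 0.66 M of partner, 5.2% of the left-handed substrate's charge remained, which gives a substrate excess of 62.9%; that neighbour held 63.0%.

The earlier runs and the new flask are calculated on assumed constants.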